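**Plan**

Skeleton numbering: C1 benzoyl bridgehead; C2, C4, C9 ketones; C3 spiro carbon; C5 geranyl bridgehead; C6 CH2; C7 CH; C8 CMe2; C10 CH2; C11 CH; C12 CMe2; C13, C14 CH2 of the cyclopentane.
Retrosynthesis: cut C5–C6 (ring B of the cage) first, then C3–C4 and C1–C9 together (ring A), then C1–C2 (seven-membered ring), then C10–C11 (arm on the cyclopentane).
Forward: a C11-defined cyclopentene receives the C10–C7–C8–C1 arm by Carroll rearrangement; the ring C1–C2–C3–C11–C10–C7–C8 closes by Claisen condensation; ring A is laid across it; ring B closes last by radical addition of C5 to C6.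
Enabling feature: the C2 ketone of the seven-membered ring C1–C2–C3–C11–C10–C7–C8 has two enolisable α-carbons, C1 (also activated by benzoyl) and the ring-fusion carbon C3, which the three-carbon unit C9–C5–C4 can bridge to give ring A (C1–C2–C3–C4–C5–C9).
Stereochemistry: C11 comes from a CBS reduction relayed by a suprafacial [3,3] shift; C11 then directs C1 and C3 in the annulation; C5 and C7 are fixed by the cage.

Key step: step 14

Remark on the chemistry: C3 in 13–17 is enolisable and is planarised in step 14, so the cis isomers are drawn and the C3 epimers would serve equally; 17 and 24 are written as one enol tautomer.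

**Route**

Step 1
Reactants: 1 4,4-dimethylcyclopent-2-en-1-one
Product: 3 2-bromo-4,4-dimethylcyclopent-2-en-1-one, via dibromo ketone 2 (not isolated)
Conditions: Br2, CH2Cl2, 0 °C; then Et3N, 0 °C → rt
Reagents that add atoms: bromine, BrBr
Why: Bromine adds across the enone and Et3N removes HBr from the dibromide by E1cB elimination (α-bromination of an enone), leaving bromine on the carbon that becomes C3.

Step 2
Reactants: 3 2-bromo-4,4-dimethylcyclopent-2-en-1-one
Product: 4 (1S)-2-bromo-4,4-dimethylcyclopent-2-en-1-ol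
Conditions: (R)-2-methyl-CBS-oxazaborolidine (10 mol %), BH3·SMe2, THF, −20 °C; MeOH quench
Reagents that add atoms: none
Why: CBS reduction, in which the bromoalkenyl side acts as the large group, so the (R)-catalyst should deliver hydride to give the (S)-carbinol that is later relayed to C11.

Step 3
Reactants: 5 3,3-dimethyloxolane-2,5-dione (2,2-dimethylsuccinic anhydride)
Product: 6 4-[methoxy(methyl)amino]-2,2-dimethyl-4-oxobutanoic acid
Conditions: MeNHOMe·HCl, Et3N, CH2Cl2, 0 °C → rt; 1 M HCl work-up
Reagents that add atoms: N,O-dimethylhydroxylamine hydrochloride, CNOC.Cl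
Why: Aminolysis of a cyclic anhydride, in which the amine attacks the carbonyl next to CH2 and not the one shielded by the gem-dimethyl group, so the free acid sits on the quaternary carbon (future C8, acid carbon future C7).

Step 4
Reactants: 6 4-[methoxy(methyl)amino]-2,2-dimethyl-4-oxobutanoic acid
Product: 7 5-{1-hydroxy-4-[methoxy(methyl)amino]-2,2-dimethyl-4-oxobutylidene}-2,2-dimethyl-1,3-dioxane-4,6-dione
Conditions: Meldrum's acid, DCC, DMAP, CH2Cl2, 0 °C → rt
Reagents that add atoms: Meldrum's acid (2,2-dimethyl-1,3-dioxane-4,6-dione), CC1(C)OC(=O)CC(=O)O1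
Why: Carbodiimide-mediated C-acylation of Meldrum's acid through the acylpyridinium gives the acyl Meldrum's acid, a storable acylketene precursor that supplies C10.

Step 5
Reactants: 7 acyl Meldrum's acid from step 4; 4 (1S)-2-bromo-4,4-dimethylcyclopent-2-en-1-ol
Product: 11 5-[(1R)-2-bromo-5,5-dimethylcyclopent-2-en-1-yl]-N-methoxy-N,3,3-trimethyl-4-oxopentanamide, via acylketene 8 (not isolated), via β-keto ester 9 (not isolated), via β-keto acid 10 (not isolated)
Conditions: 1,2-dichlorobenzene, 110 °C, then 180 °C
Reagents that add atoms: none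
Why: Thermolysis of 7 gives acylketene 8, which 4 traps as β-keto ester 9, and the Carroll rearrangement ([3,3] shift of the enol, then loss of CO2 from 10) should form C10–C11 suprafacially, so the new bond enters on the ring face that oxygen leaves and the (S)-carbinol becomes (R)-C11.

Step 6
Reactants: 11 5-[(1R)-2-bromo-5,5-dimethylcyclopent-2-en-1-yl]-N-methoxy-N,3,3-trimethyl-4-oxopentanamide
Product: 12 methyl (5R)-5-{5-[methoxy(methyl)amino]-3,3-dimethyl-2,5-dioxopentyl}-4,4-dimethylcyclopent-1-ene-1-carboxylate
Conditions: Pd(OAc)2 (5 mol %), dppp, CO (1 atm), MeOH, Et3N, DMF, 70 °C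
Reagents that add atoms: carbon monoxide, [C-]#[O+]; methanol, CO
Why: Palladium-catalysed methoxycarbonylation of the alkenyl bromide (oxidative addition to zerovalent palladium, CO insertion, methanolysis) installs C2 as a methyl ester on C3.

Step 7
Reactants: 12 methyl (5R)-5-{5-[methoxy(methyl)amino]-3,3-dimethyl-2,5-dioxopentyl}-4,4-dimethylcyclopent-1-ene-1-carboxylate
Product: 13 methyl (1S,2S)-2-{5-[methoxy(methyl)amino]-3,3-dimethyl-2,5-dioxopentyl}-3,3-dimethylcyclopentane-1-carboxylate
Conditions: H2 (1 atm), Pd/C, EtOAc, rt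
Reagents that add atoms: none
Why: Heterogeneous hydrogenation of the conjugated alkene should add hydrogen to the face away from the C11 arm and give mainly the cis ester, at a stage where no other alkene is present and the ketone, amide and C11 are untouched.

Step 8
Reactants: 13 methyl (1S,2S)-2-{5-[methoxy(methyl)amino]-3,3-dimethyl-2,5-dioxopentyl}-3,3-dimethylcyclopentane-1-carboxylate
Product: 14 methyl (1S,2S)-2-{5-[methoxy(methyl)amino]-3,3-dimethyl-2-methylidene-5-oxopentyl}-3,3-dimethylcyclopentane-1-carboxylate
Conditions: Zn, CH2Br2, TiCl4, THF–CH2Cl2, 0 °C → rt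
Reagents that add atoms: dibromomethane, BrCBr
Why: Lombardo–Takai methylenation, whose non-basic gem-dimetallic reagent should convert the hindered, enolisable C7 ketone into the C7=C6 methylene without touching ester or amide and without base-induced cyclisation of the γ-keto amide.

Step 9
Reactants: 14 methyl (1S,2S)-2-{5-[methoxy(methyl)amino]-3,3-dimethyl-2-methylidene-5-oxopentyl}-3,3-dimethylcyclopentane-1-carboxylate
Product: 16 methyl (1S,2S)-2-(3,3-dimethyl-2-methylidene-5-oxo-5-phenylpentyl)-3,3-dimethylcyclopentane-1-carboxylate, via magnesium hemiaminal 15 (not isolated)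
Conditions: PhMgBr (1.2 equiv), THF, −20 → 0 °C; sat. aq. NH4Cl
Reagents that add atoms: phenylmagnesium bromide, Br[Mg]c1ccccc1
Why: Weinreb ketone synthesis, in which the amide takes up one equivalent of Grignard reagent as chelated adduct 15 and releases the phenyl ketone only on work-up, while the more hindered ring ester should react more slowly at low temperature.

Step 10
Reactants: 16 methyl (1S,2S)-2-(3,3-dimethyl-2-methylidene-5-oxo-5-phenylpentyl)-3,3-dimethylcyclopentane-1-carboxylate
Product: 17 [(3aS,8aS)-4-hydroxy-1,1,6,6-tetramethyl-7-methylidene-1,2,3,3a,6,7,8,8a-octahydroazulen-5-yl](phenyl)methanone (enol form of the 2-benzoyl ketone)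
Conditions: KOtBu (2.2 equiv), THF (0.01 M), 0 °C → rt; 1 M HCl
Reagents that add atoms: none
Why: Intramolecular Claisen condensation (7-exo-trig acyl substitution), in which the phenyl ketone can enolise only at C1 and attacks the C2 ester, helped by the gem-dimethyl group at C8 and driven by deprotonation of the product β-diketone.

Step 11
Reactants: 18 diethyl malonate; 19 geranyl bromide [(2E)-1-bromo-3,7-dimethylocta-2,6-diene]
Product: 20 diethyl 2-[(2E)-3,7-dimethylocta-2,6-dien-1-yl]propanedioate
Conditions: NaH, THF, 0 °C → rt (malonate in excess)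
Reagents that add atoms: none
Why: Malonic ester alkylation by SN2 displacement of the primary allylic bromide, which keeps the (E)-alkene and, with excess malonate, limits dialkylation.

Step 12
Reactants: 20 diethyl 2-[(2E)-3,7-dimethylocta-2,6-dien-1-yl]propanedioate
Product: 21 2-[(2E)-3,7-dimethylocta-2,6-dien-1-yl]propanedioic acid
Conditions: KOH, EtOH–H2O, rt → 50 °C; then cold 1 M HCl
Reagents that add atoms: potassium hydroxide, [K+].[OH-]
Why: Saponification under mild conditions with cold acidification should give the malonic acid without decarboxylation.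

Step 13
Reactants: 21 2-[(2E)-3,7-dimethylocta-2,6-dien-1-yl]propanedioic acid
Product: 22 2-[(2E)-3,7-dimethylocta-2,6-dien-1-yl]propanedioyl dichloride
Conditions: 1-chloro-N,N,2-trimethylprop-1-en-1-amine (2.1 equiv), CH2Cl2, 0 °C → rt; used crude
Reagents that add atoms: 1-chloro-N,N,2-trimethylprop-1-en-1-amine, CC(C)=C(Cl)N(C)C
Why: The α-chloroenamine (Ghosez reagent) converts both acids into acid chlorides under neutral conditions with only an amide as by-product, so no HCl is present to add to the trisubstituted alkenes.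

Step 14
Reactants: 17 enolised 2-benzoyl hydroazulenone; 22 geranylmalonyl dichloride
Product: 24 ring A trione (skeleton numbering): ring A C1–C2–C3–C4–C5–C9 bridging C1 and C3 of the seven-membered ring on the face away from the cyclopentane, benzoyl on C1, (E)-geranyl on C5, C4–C5 enol, C2 and C9 ketones, methylene on C7, C3 (S), C11 (R), via C1-acylated acid chloride 23 (not isolated)
Conditions: MgCl2 (2 equiv), Et3N (4.5 equiv), MeCN–CH2Cl2, −20 °C, slow addition of 22, → rt; then DMAP (0.2 equiv), rt; 1 M HCl
Reagents that add atoms: none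
Why: Proposed new method: MgCl2 and Et3N turn 17 into its magnesium chelate, which should be C-acylated at C1 by 22 or by the chlorocarbonyl ketene that Et3N makes from it (bond C1–C9) to give 23; the C2 ketone of 23 can then enolise only towards C3, and this enol attacks C4 (acid chloride or acylketene) to form bond C3–C4. The closest known reaction type is the Effenberger α,α′-annulation of ketone enol ethers with malonyl dichloride, here merged with the MgCl2/Et3N C-acylation of 1,3-dicarbonyl compounds; neither has been shown for a 2-acyl cycloheptanone whose first acylation makes a quaternary triacyl carbon. Ring A (C1–C2–C3–C4–C5–C9) closes by a 6-(enolendo)-exo-trig acyl substitution across the seven-membered ring. C1 is expected to be acylated on the face of the seven-membered ring away from the cyclopentane, and the C9–C5–C4 chain held on that face can reach the C2=C3 enol only anti to C10, that is cis to the C11 hydrogen, so C11 controls both new centres and the cis ring fusion is kept. The step needs acylation on carbon and not on oxygen at both sites: magnesium chelation favours carbon at C1, and at C3 an enol lactone formed on oxygen should be returned by DMAP-mediated acyl transfer, because only the C-acylated trione has the acidic C5–H between C4 and C9 and leaves the equilibrium as its enolate. Slow addition of 22 at low temperature should keep its ketene from self-condensing.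

Step 15
Reactants: 24 ring A trione
Product: 25 target CNP0168637.1 (24 with the added bond C5–C6 closing ring B C5–C6–C7–C8–C1–C9 and hydrogen on C7; configuration as in the SMILES)
Conditions: Mn(OAc)3·2H2O (2.2 equiv), degassed EtOH, rt → 50 °C
Reagents that add atoms: none
Why: Manganese triacetate oxidative radical cyclisation with reductive termination, in which the C5 radical from the enolised C4–C5–C9 diketone adds 6-endo-trig to the unsubstituted methylene carbon C6 (5-exo attack on the fully substituted C7 is disfavoured), the C7 bridgehead radical cannot flatten for oxidation and should take hydrogen from ethanol, and the cage allows only one configuration at C5 and C7.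

**Compound list**

1 | 4,4-dimethylcyclopent-2-en-1-one | CC1(C)CC(=O)C=C1 | starting material
2 | 2,3-dibromo-4,4-dimethylcyclopentan-1-one (formed and consumed in step 1) | CC1(C)CC(=O)C(Br)C1Br | intermediate
3 | 2-bromo-4,4-dimethylcyclopent-2-en-1-one | CC1(C)CC(=O)C(Br)=C1 | intermediate
4 | (1S)-2-bromo-4,4-dimethylcyclopent-2-en-1-ol | O[C@H]1CC(C)(C)C=C1Br | intermediate
5 | 3,3-dimethyloxolane-2,5-dione (2,2-dimethylsuccinic anhydride) | CC1(C)CC(=O)OC1=O | starting material
6 | 4-[methoxy(methyl)amino]-2,2-dimethyl-4-oxobutanoic acid | CON(C)C(=O)CC(C)(C)C(=O)O | intermediate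
7 | 5-{1-hydroxy-4-[methoxy(methyl)amino]-2,2-dimethyl-4-oxobutylidene}-2,2-dimethyl-1,3-dioxane-4,6-dione | CON(C)C(=O)CC(C)(C)C(O)=C1C(=O)OC(C)(C)OC1=O | intermediate
8 | N-methoxy-N,3,3-trimethyl-4,6-dioxohex-5-enamide (acylketene, formed and consumed in step 5) | CON(C)C(=O)CC(C)(C)C(=O)C=C=O | intermediate
9 | (1S)-2-bromo-4,4-dimethylcyclopent-2-en-1-yl 6-[methoxy(methyl)amino]-4,4-dimethyl-3,6-dioxohexanoate (formed and consumed in step 5) | CON(C)C(=O)CC(C)(C)C(=O)CC(=O)O[C@H]1CC(C)(C)C=C1Br | intermediate
10 | 2-[(1R)-2-bromo-5,5-dimethylcyclopent-2-en-1-yl]-6-[methoxy(methyl)amino]-4,4-dimethyl-3,6-dioxohexanoic acid (formed and consumed in step 5) | CON(C)C(=O)CC(C)(C)C(=O)C(C(=O)O)[C@H]1C(Br)=CCC1(C)C | intermediate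
11 | 5-[(1R)-2-bromo-5,5-dimethylcyclopent-2-en-1-yl]-N-methoxy-N,3,3-trimethyl-4-oxopentanamide | CON(C)C(=O)CC(C)(C)C(=O)C[C@H]1C(Br)=CCC1(C)C | intermediate
12 | methyl (5R)-5-{5-[methoxy(methyl)amino]-3,3-dimethyl-2,5-dioxopentyl}-4,4-dimethylcyclopent-1-ene-1-carboxylate | CON(C)C(=O)CC(C)(C)C(=O)C[C@H]1C(C(=O)OC)=CCC1(C)C | intermediate
13 | methyl (1S,2S)-2-{5-[methoxy(methyl)amino]-3,3-dimethyl-2,5-dioxopentyl}-3,3-dimethylcyclopentane-1-carboxylate | COC(=O)[C@H]1CCC(C)(C)[C@H]1CC(=O)C(C)(C)CC(=O)N(C)OC | intermediate
14 | methyl (1S,2S)-2-{5-[methoxy(methyl)amino]-3,3-dimethyl-2-methylidene-5-oxopentyl}-3,3-dimethylcyclopentane-1-carboxylate | COC(=O)[C@H]1CCC(C)(C)[C@H]1CC(=C)C(C)(C)CC(=O)N(C)OC | intermediate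
15 | methyl (1S,2S)-2-{5-[(bromomagnesio)oxy]-5-[methoxy(methyl)amino]-3,3-dimethyl-2-methylidene-5-phenylpentyl}-3,3-dimethylcyclopentane-1-carboxylate (formed in step 9, cleaved on work-up) | COC(=O)[C@H]1CCC(C)(C)[C@H]1CC(=C)C(C)(C)CC(O[Mg]Br)(c1ccccc1)N(C)OC | intermediate
16 | methyl (1S,2S)-2-(3,3-dimethyl-2-methylidene-5-oxo-5-phenylpentyl)-3,3-dimethylcyclopentane-1-carboxylate | COC(=O)[C@H]1CCC(C)(C)[C@H]1CC(=C)C(C)(C)CC(=O)c1ccccc1 | intermediate
17 | [(3aS,8aS)-4-hydroxy-1,1,6,6-tetramethyl-7-methylidene-1,2,3,3a,6,7,8,8a-octahydroazulen-5-yl](phenyl)methanone | O=C(c1ccccc1)C1=C(O)[C@H]2CCC(C)(C)[C@H]2CC(=C)C1(C)C | intermediate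
18 | diethyl malonate | CCOC(=O)CC(=O)OCC | starting material
19 | geranyl bromide, (2E)-1-bromo-3,7-dimethylocta-2,6-diene | CC(C)=CCC/C(C)=C/CBr | starting material
20 | diethyl 2-[(2E)-3,7-dimethylocta-2,6-dien-1-yl]propanedioate | CC(C)=CCC/C(C)=C/CC(C(=O)OCC)C(=O)OCC | intermediate
21 | 2-[(2E)-3,7-dimethylocta-2,6-dien-1-yl]propanedioic acid | CC(C)=CCC/C(C)=C/CC(C(=O)O)C(=O)O | intermediate
22 | 2-[(2E)-3,7-dimethylocta-2,6-dien-1-yl]propanedioyl dichloride | CC(C)=CCC/C(C)=C/CC(C(Cl)=O)C(Cl)=O | intermediate
23 | diketo form of 17 carrying on C1 the 2-(chlorocarbonyl)-5,9-dimethyldeca-4,8-dienoyl group, C9 on the face away from the cyclopentane (formed and consumed in step 14) | CC(C)=CCC/C(C)=C/CC(C(Cl)=O)C(=O)[C@]1(C(=O)c2ccccc2)C(=O)[C@H]2CCC(C)(C)[C@H]2CC(=C)C1(C)C | intermediate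
24 | ring A trione: cyclopentane-fused bicyclo[4.3.1]decane with bridgeheads C1 (benzoyl) and C3 (spiro carbon), C2 and C9 ketones, C4–C5 enol with (E)-geranyl on C5, methylene on C7, gem-dimethyl on C8 and C12; C3 (S), C11 (R) | CC(C)=CCC/C(C)=C/CC1=C(O)[C@]23CCC(C)(C)[C@H]2CC(=C)C(C)(C)[C@](C(=O)c2ccccc2)(C1=O)C3=O | intermediate
25 | target CNP0168637.1: caged tetraketone, 24 with the bond C5–C6 and hydrogen on C7 | CC(C)=CCC/C(C)=C/C[C@@]12C[C@H]3C[C@@H]4C(C)(C)CC[C@]4(C1=O)C(=O)[C@@](C(=O)c1ccccc1)(C2=O)C3(C)C | target

**Step count and risks**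

Total steps: 15. Longest linear sequence: 10 steps (1, 2, 5, 6, 7, 8, 9, 10, 14, 15).

Steps most likely to fail:

1. Step 14 (labelled as a new method). Acylation on oxygen may outrun acylation on carbon at the crowded C1, and the ketene from 22 may self-condense. The fallback introduces the benzoyl group after ring A, using known chemistry. Setting out from 14, LiN(SiMe3)2 (THF, −78 → 0 °C) would close the seven-membered ring from the other side, the C3 ester enolate attacking the N-methoxy-N-methylamide, to give the cis-fused β-keto ester methyl (3aR,8aR)-1,1,6,6-tetramethyl-7-methylidene-4-oxo-octahydroazulene-3a-carboxylate F1. Krapcho dealkoxycarbonylation (LiCl, wet DMSO, 150 °C) would give the ketone (3aS,8aS)-1,1,6,6-tetramethyl-7-methylidene-octahydroazulen-4-one F2, and LiN(iPr)2/TBSCl its tert-butyldimethylsilyl enol ether F3 (either regioisomer would serve). Effenberger cyclisation of this enol ether with 22 (Et2O, −20 °C → rt; then KOH, BnEt3NCl) would give the debenzoyl analogue of 24 with hydrogen on C1, F4. O-Methylation (Me3SiCHN2) would give its C4 methyl enol ether F5; bridgehead lithiation at C1 (lithium 2,2,6,6-tetramethylpiperidide, THF, −78 °C) and trapping with benzoyl chloride would give the C4 methyl enol ether of 24, F6; LiCl in DMSO (120 °C) would remove the methyl group and rejoin the route at 24.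

2. Step 15. Oxidation of the C7 radical to the cation and capture by solvent may outrun hydrogen abstraction. The fallback generates the radical reductively. From 24, PhSeCl and pyridine (CH2Cl2, 0 °C) would give the C5 phenylselanyl triketone F8; Bu3SnH with AIBN (slow addition, benzene, 80 °C) would generate the same C5 radical, cyclise it onto C6 and quench the C7 radical with tin hydride, arriving at 25.

3. Step 10. Closure of the seven-membered ring by the hindered ketone enolate may be slow enough for intermolecular condensation to compete. The fallback closes the ring before the phenyl group is added. From 14, LiN(iPr)2 (THF, −78 → 0 °C) would form the more nucleophilic amide enolate at C1, which attacks the C2 ester to give the cyclic β-keto amide (3aS,8aS)-N-methoxy-N,1,1,6,6-pentamethyl-7-methylidene-4-oxo-decahydroazulene-5-carboxamide F7; excess PhMgBr (THF, 0 °C → rt) would then add to the amide of its magnesium enolate and work-up would give 17.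

**Further compounds**

F1 | step 14 | methyl (3aR,8aR)-1,1,6,6-tetramethyl-7-methylidene-4-oxo-octahydroazulene-3a-carboxylate | COC(=O)[C@]12CCC(C)(C)[C@H]1CC(=C)C(C)(C)CC2=O
F2 | step 14 | (3aS,8aS)-1,1,6,6-tetramethyl-7-methylidene-octahydroazulen-4-one | O=C1[C@H]2CCC(C)(C)[C@H]2CC(=C)C(C)(C)C1
F3 | step 14 | tert-butyldimethylsilyl enol ether of F2 (C1=C2 in skeleton numbering) | CC(C)(C)[Si](C)(C)OC=1[C@H]2CCC(C)(C)[C@H]2CC(=C)C(C)(C)C=1
F4 | step 14 | debenzoyl analogue of 24 (hydrogen on C1) | CC(C)=CCC/C(C)=C/CC1=C(O)[C@]23CCC(C)(C)[C@H]2CC(=C)C(C)(C)[C@H](C1=O)C3=O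
F5 | step 14 | C4 methyl enol ether of F4 | CC(C)=CCC/C(C)=C/CC1=C(OC)[C@]23CCC(C)(C)[C@H]2CC(=C)C(C)(C)[C@H](C1=O)C3=O
F6 | step 14 | C4 methyl enol ether of 24 | CC(C)=CCC/C(C)=C/CC1=C(OC)[C@]23CCC(C)(C)[C@H]2CC(=C)C(C)(C)[C@](C(=O)c2ccccc2)(C1=O)C3=O
F7 | step 10 | (3aS,8aS)-N-methoxy-N,1,1,6,6-pentamethyl-7-methylidene-4-oxo-decahydroazulene-5-carboxamide | CON(C)C(=O)C1C(=O)[C@H]2CCC(C)(C)[C@H]2CC(=C)C1(C)C
F8 | step 15 | C5 phenylselanyl derivative of the triketone form of 24 | CC(C)=CCC/C(C)=C/CC1([Se]c4ccccc4)C(=O)[C@]23CCC(C)(C)[C@H]2CC(=C)C(C)(C)[C@](C(=O)c2ccccc2)(C1=O)C3=O
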